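The data were computed for substances that don't exist, and the scatter is random.

Begin with a subtraction, the easiest thing the runs below allow.

| flask | solid substrate | reagent | temperature | remark | time |
|---|---|---|---|---|---|
| east | 0.27 M | 0.44 M | 25 °C | run made earlier |  |
| north | 0.80 M | 0.44 M | 25 °C | run made earlier |  |
| grey | 0.40 M | 2.00 M |  | at 5 °C throughout | 1.0 d |
| violet | 0.40 M | 0.440 M |  | at 25 °C until 20 h, from then on at 5 °C | 3.0 d |

| run | time / h | target / % | solid substrate / % |
|---|---|---|---|
| east | 3.00 | 0 | 90 |
| east | 8.00 | 8 | 88 |
| east | 20.0 | 24 | 62 |
| east | 40.0 | 46 | 25 |
| north | 3.00 | 2 | 96 |
| north | 8.00 | 1 | 96 |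
| north | 20.0 | 10 | 83 |
| north | 40.0 | 18 | 74 |

(standard deviation of a reading: 2 percentage points)

1. the winner by amount of target, in percent of the solid substrate charged; "neither" if no more than 2 percentage points parts them (grey / violet / neither)
2. how much target is there at the end, in percent of the solid substrate charged: grey
3. how much target is there at the end, in percent of the solid substrate charged: violet

- a species is counted by the solid substrate in it: one homo dimer counts as two
- given per volume of solution although it is solid: solid substrate
- steps under discussion: target + by-product -> side product; 2 starting material -> homo dimer; starting material + reagent -> intermediate + by-product; solid substrate <-> starting material; intermediate -> target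
- at the start none of the solid substrate is in solution
- what has only dissolved of solid substrate counts as not reacted
- the earlier runs do not show what temperature does; that part of a forecast is a guess

Between its second and last readings the east run loses solid substrate at a fraction of its charge of 0.0197 h⁻¹, the north run at 0.00687 h⁻¹. Divide: east's fraction is 2.87 times north's, and north's charge is 2.96 times east's. So, as far as these readings show, the solid substrate leaves both runs at one amount per hour, which you can read as a rate-limiting step in dissolving. Scaled to a charge of 0.40 M, that gives 0.0135 h⁻¹, the feed fraction: the part of a charge leaving the solid per hour, inverse to the charge in these two runs.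

Next, you use it. At the last readings target averages 65.3 % of what has left the solid. The second readings then put target behind that line by about 3.77 h, a noisy reading, which I take as the holding time of the intermediate pool.

At 5 °C I guess that the feed stays and the holding time grows 10-fold, to 37.7 h. A pool filled steadily and emptying with that time gives grey 5.51 %. Violet banks 17.7 % while warm, then adds the cold part over 52.0 h, reaching 38.6 %. By this reckoning violet's solid lasts to the end, since the feed totals 97.3 % of the charge.

The guess is the weak link, so reforge it at 20-fold: that gives grey 3.04 % and violet 30.4 %. Violet still leads.

The forecast said violet, with 10 % for grey and 30 % for violet: “Violet should win, though the temperature effect is a guess.”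

The flasks give 5.11 % in grey and 32.5 % in violet, so violet wins, and my violet stood 6.1 percentage points high.

    target + by-product → side product (k = 0.00350 L mol⁻¹ min⁻¹, Ea = 68.0 kJ mol⁻¹)
    2 starting material → homo dimer (k = 5.00 × 10⁻⁶ L mol⁻¹ min⁻¹, Ea = 74.0 kJ mol⁻¹)
    starting material + reagent → intermediate + by-product (k = 0.180 L mol⁻¹ min⁻¹, Ea = 58.0 kJ mol⁻¹)
    solid substrate ⇌ starting material, rate k4*(cs4 - [starting material]) while solid is left; crystals form when [starting material] > cs4 (solubility = 0.0910 M, k = 9.80 × 10⁻⁴ min⁻¹)
    intermediate → target (k = 0.00510 min⁻¹, Ea = 102 kJ mol⁻¹)
    (constants at 25 °C)

Now charge violet's neighbour with 0.68 M of solid substrate, the other charges and the time held. The same feed is a smaller fraction of that charge, 0.00795 h⁻¹, so 57.3 % should leave the solid, and violet's target scales to 19.1 %. The neighbour lost 51.5 % of its solid, and its target stands at 19.1 %.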